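**Assumptions:** (S)-(+)-linalool (≥95% ee), (2E,6E)-farnesyl acetate and prenyl phenyl sulfone are purchasable. Numbering follows the hexaprenyl chain: ring C1–C14, with C14 the ring CH and C15 the carbinol. The target is (14R,15S).

## Retrosynthetic overview
1. The target comes from C1–C14 bond formation, done last: an electroreductive, alkoxide-directed Ni macrocyclisation of allylic acetate **12** onto its E-disubstituted C13=C14 alkene. The C14 centre is set relative to C15 here, and C13 becomes CH2 by protonolysis.
2. **12** comes from cross-metathesis of (S)-nerolidol (**6**) with the tetraene acetate **11**, which forms the C12–C13 bond.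
3. **6** comes from (S)-linalool (**1**) by SeO2 oxidation, chlorination and a prenyl-sulfone chain extension. **11** comes from farnesyl acetate (**7**) by SeO2 oxidation, chlorination and vinyl–Cu coupling.
4. The only ring is the 14-membered one, closed in the final step. C15 is the linalool carbinol and is never touched.

## Route

**Step 1**
Reactants: **1** (S)-(+)-linalool
Product: **2** (3S,6E)-3,7-dimethylocta-1,6-diene-3,8-diol
Conditions: SeO2 (10 mol%), TBHP (2 equiv), CH2Cl2, rt
Reagents that add atoms: SeO2 (O=[Se]=O), the oxygen source; TBHP is the reoxidant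
Why: Riley allylic oxidation (ene, then [2,3]) hydroxylates the E-methyl of the trisubstituted alkene selectively, and the vinyl group and C3 carbinol are untouched.

**Step 2**
Reactants: **2**
Product: **3** (3S,6E)-8-chloro-3,7-dimethylocta-1,6-dien-3-ol
Conditions: MsCl, LiCl, 2,4,6-collidine, DMF, 0 °C
Reagents that add atoms: LiCl ([Li+].[Cl-])
Why: Meyers mesylation/chloride displacement converts only the primary allylic alcohol, and the tertiary allylic alcohol is unreactive under these conditions.

**Step 3**
Reactants: **3**; **4** prenyl phenyl sulfone (CC(C)=CCS(=O)(=O)c1ccccc1)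
Product: **5** (3S,6E)-3,7,11-trimethyl-9-(phenylsulfonyl)dodeca-1,6,10-trien-3-ol
Conditions: **4** (1.5 equiv), n-BuLi (3.3 equiv), THF/HMPA 10:1, −78 → −30 °C
Reagents that add atoms: none (n-BuLi is only a base; **4** is the reactant)
Why: Biellmann-type α-alkylation of the prenyl sulfone carbanion by the primary allylic chloride forms the head-to-tail C20–C21 bond at the sulfone carbon. The sulfone stereocentre is destroyed in the next step.

**Step 4**
Reactants: **5**
Product: **6** (3S,6E)-3,7,11-trimethyldodeca-1,6,10-trien-3-ol, (S)-nerolidol
Conditions: Li, EtNH2/THF, −78 °C, 10 min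
Reagents that add atoms: none (only H is added)
Why: Dissolving-metal desulfonylation removes the allylic sulfone with retention of the alkene position and geometry, and C3 is not involved.

**Step 5**
Reactants: **7** (2E,6E)-farnesyl acetate
Product: **8** (2E,6E,10E)-12-hydroxy-3,7,11-trimethyldodeca-2,6,10-trien-1-yl acetate
Conditions: SeO2 (10 mol%), TBHP (2 equiv), CH2Cl2, rt
Reagents that add atoms: SeO2 (O=[Se]=O)
Why: Riley oxidation is selective for the most accessible terminal isopropylidene and gives the E-allylic alcohol (trans to the chain).

**Step 6**
Reactants: **8**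
Product: **9** (2E,6E,10E)-12-chloro-3,7,11-trimethyldodeca-2,6,10-trien-1-yl acetate
Conditions: MsCl, LiCl, 2,4,6-collidine, DMF, 0 °C
Reagents that add atoms: LiCl ([Li+].[Cl-])
Why: The same Meyers chlorination is used, and the allylic acetate survives.

**Step 7**
Reactants: **9**; **10** vinylmagnesium bromide (C=C[Mg]Br)
Product: **11** (2E,6E,10E)-3,7,11-trimethyltetradeca-2,6,10,13-tetraen-1-yl acetate
Conditions: **10** (1.2 equiv), Li2CuCl4 (5 mol%), THF, −30 °C
Reagents that add atoms: none (**10** is the reactant)
Why: Cu-catalysed SN2 (α) coupling of a primary allylic chloride with a Grignard reagent forms C12–C13 with retention of the E alkene; the allylic acetate is far less reactive at −30 °C.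

**Step 8**
Reactants: **6**; **11**
Product: **12** (2E,6E,10E,13E,15S,18E)-15-hydroxy-3,7,11,15,19,23-hexamethyltetracosa-2,6,10,13,18,22-hexaen-1-yl acetate
Conditions: Hoveyda–Grubbs II (5 mol%), CH2Cl2 (0.05 M), 40 °C, N2 sweep to remove ethylene; **11** (1.5 equiv)
Reagents that add atoms: none (ethylene is lost)
Why: Cross-metathesis between two monosubstituted vinyl groups gives the E-1,2-disubstituted alkene, and the trisubstituted alkenes are inert; C15 is not involved.

**Step 9**
Reactants: **12**
Product: **13** colleterpenol
Conditions: NiBr2·diglyme (10 mol%), 4,4′-di-tert-butylbipyridine (12 mol%), nBu4NBF4 (0.1 M), DMF/THF 1:1, MeOH (10 equiv), undivided cell, Zn anode/carbon-felt cathode, 2 mA constant current, rt, **12** added by syringe pump over 12 h to 0.002 M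
Reagents that add atoms: none (the added H comes from MeOH; electrons from electrolysis)
Why: Proposed new method: Ni(0) generated at the cathode ionises the primary allylic acetate to a (π-allyl)Ni species, and the tertiary alkoxide binds Ni.
- Syn 1,2-insertion of the C13=C14 alkene puts C1 on C14 and Ni on C13, forming a five-membered oxanickelacycle and closing the 14-membered ring. Syn insertion leaves C14–H anti to Ni, which suppresses β-H elimination.
- MeOH protonolysis gives C13H2, and the cathode regenerates Ni(0).
- In the favoured rotamer the small Me group is "inside", eclipsing the alkene. The oxygen sits perpendicular on the face that delivers Ni, and the CH2R chain is "outside" near C14–H. This gives (14R) relative to the fixed (15S).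
- The primary allyl terminus reacts, and the E geometry of C2=C3 is kept through the syn-π-allyl.
- The closest known chemistry is Ni-catalysed alcohol-directed alkene 1,2-difunctionalisation, intramolecular (macrocyclic) Heck-type insertion, and Ni-catalysed reductive allylation.

## Compound list
1 | (S)-(+)-linalool | C=C[C@@](C)(O)CCC=C(C)C | starting material
2 | (3S,6E)-8-hydroxylinalool | C=C[C@@](C)(O)CC/C=C(\C)CO | intermediate
3 | (3S,6E)-8-chlorolinalool | C=C[C@@](C)(O)CC/C=C(\C)CCl | intermediate
4 | prenyl phenyl sulfone | CC(C)=CCS(=O)(=O)c1ccccc1 | starting material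
5 | allylic sulfone adduct | C=C[C@@](C)(O)CC/C=C(\C)CC(C=C(C)C)S(=O)(=O)c1ccccc1 | intermediate
6 | (S)-(E)-nerolidol | C=C[C@@](C)(O)CC/C=C(\C)CCC=C(C)C | intermediate
7 | (2E,6E)-farnesyl acetate | CC(C)=CCC/C(C)=C/CC/C(C)=C/COC(C)=O | starting material
8 | 12-hydroxyfarnesyl acetate | OC/C(C)=C/CC/C(C)=C/CC/C(C)=C/COC(C)=O | intermediate
9 | 12-chlorofarnesyl acetate | ClC/C(C)=C/CC/C(C)=C/CC/C(C)=C/COC(C)=O | intermediate
10 | vinylmagnesium bromide | C=C[Mg]Br | starting material
11 | tetraene acetate | C=CC/C(C)=C/CC/C(C)=C/CC/C(C)=C/COC(C)=O | intermediate
12 | macrocyclisation precursor | CC(C)=CCC/C(C)=C/CC[C@](C)(O)/C=C/C/C(C)=C/CC/C(C)=C/CC/C(C)=C/COC(C)=O | intermediate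
13 | colleterpenol | CC(C)=CCC/C(C)=C/CC[C@](C)(O)[C@H]1C/C=C(\C)CC/C=C(\C)CC/C=C(\C)CC1 | target

## Totals
- Total steps: 9.
- Longest linear sequence: 6 (1 → 2 → 3 → 5 → 6 → 12 → 13).

## Three steps most likely to fail
1. **Step 9 (new step).** The insertion may fail next to the quaternary carbinol, the C14 dr may be low, or oligomers or β-H-elimination (Heck-type) products may form.
   - Fallback (known chemistry, different approach): take C14 from (R)-(+)-limonene, which maps onto C14 with the same (R) descriptor.
   - Open the ring (epoxide/diol, then Pb(OAc)4 or NaIO4) to the keto-aldehyde, and build the two E-trisubstituted arms by Horner–Wadsworth–Emmons olefinations.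
   - Close the ring by Corey-type Ni(0) allyl–allyl coupling of the bis-allylic bromide.
   - Set C15 last by Felkin-type addition of homogeranyl-MgBr to the methyl ketone from the isopropenyl group, and separate diastereomers.
2. **Step 8 (cross-metathesis).** The hindered tertiary-allylic vinyl group and the skipped-diene partner may give homodimers, E/Z mixtures or alkene isomerisation.
   - Fallback: Ru-catalysed dehydrogenative borylation of **6** to the (E)-alkenyl-Bpin, then Pd- or Cu-catalysed Suzuki-type allyl coupling with chloride **9**, then vinylation-free assembly of **12** in the same way.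
3. **Step 4 (Li/EtNH2).** The free vinyl group or tertiary alkoxide may be reduced or isomerised.
   - Fallback: selectively epoxidise the prenyl alkene of **1**, cleave it to the C6 aldehyde, and install the E-trisubstituted C18=C19 alkene by Schlosser-modified Wittig with the ylide of 2-bromo-6-methylhept-5-ene.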